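Theta is read at 10 h and zeta at 5.0 h from one charge, so the later reading gives longer chains if the chains already stand at the earlier one.

| flask | Z | X | remark | time |
|---|---|---|---|---|
| maple | 0.25 M | 2 mol% | run made earlier |  |
| larch | 1 M | 2 mol% | run made earlier |  |
| oak | 0.50 M | 1 mol% | run made earlier |  |
| theta | 0.50 M | 2 mol% |  | 10 h |
| zeta | 0.50 M | 2 mol% |  | 5.0 h |

- maple (time / h: L / %, Z / %): 0.833: 2, 97; 2.00: 9, 86; 4.00: 18, 71; 10.0: 42, 32
- larch (time / h: L / %, Z / %): 0.833: 16, 81; 2.00: 39, 54; 4.00: 66, 27; 10.0: 83, 4
- oak (time / h: L / %, Z / %): 1.33: 5, 91; 4.00: 21, 67; 6.00: 28, 51; 10.0: 42, 32

(each reading ± 1.5 percentage points)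

- the average divides the monomer in chains by the number of chains begun, living and dead together
- the earlier runs do not show the number of chains; that part of a forecast is a guess

1. which of the two ends with the longer chains by the average number of monomer units in a chain (chains begun, living or dead) ("neither" if they lie within 10%) (theta / zeta / neither)
2. average number of monomer units in a chain (chains begun, living or dead) at the end, theta
3. average number of monomer units in a chain (chains begun, living or dead) at the end, zeta

Two views compete. The first says chains begin throughout the run, X being used at the pace of Z. The chain count then grows with L, length stays flat, and the answer is neither. The readings permit this: they show no chain count, and L in oak still climbs from 21% at 4.00 h to 42% at 10.0 h.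

The second view says chains begin early and then grow, so length is L divided by the loading of X, up to 50.0 units for the whole charge of Z.

The lag tells them apart. Oak has the Z of both flasks but half their loading of X, and the line through its first two L readings reaches zero at 0.496 h, a reading with much scatter, which I assume carries over to both flasks unchanged by the loading. I treat this induction time as the mean wait of a chain, replacing the staggered starts by one start. I assume the wait stretches as Z falls, and as a stand-in for zeta I take larch, which holds more X in molar terms: the mean of its charge and its Z reading at 4.00 h is 63.5%. That makes the start wait, the lag divided by the mean share of Z, 0.781 h. Zeta's reading time is longer than this, and I reckon the error of the single start as the X still unstarted, 0.165% of its charge. So I side with the second view.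

The forecast sides with it too: theta, with 31 units for theta and 22 for zeta, “Guessing one chain per X, with all X initiated”.

The flask gives 32.6 for theta and 22.4 for zeta, so theta ends longer.

    Z + X → Q + L (k = 0.0450 M⁻¹ min⁻¹)
    Z + Q → L + Q, rate k2*[Q]*[Z] (k = 0.260 M⁻¹ min⁻¹)
    Z → G (k = 6.70 × 10⁻⁴ min⁻¹)

In zeta, Z + X → Q + L had 49% of its turnover up to 5.00 h behind it at 0.500 h, inside the wait of 0.781 h, and that stretch is the region of the first view, with the chain count still growing alongside L. Z + Q → L + Q and Z → G ran on, and at 5.00 h zeta holds Q 0.00991 M, X 0.943% of its charge against the reckoned 0.165%, and L 44.4%, which over the loading gives 22.2 units. The neighbour flask, zeta with 1.2 mol% of X, holds X 0.570% of its charge against the same reckoned 0.165%, and L 30.1% at 5.00 h, and L over its loading gives 25.1 units, where that flask's average stands at 25.3.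

The data are calculated from invented constants, noise included.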